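**Retrosynthetic overview**
- Target ⇐ C3-epimeric cis-bromohydrin (Mitsunobu inversion) ⇐ α′-bromo enone ⇐ spiro enone 16 (enolate bromination, then hydride reduction).
- Enone 16 ⇐ keto acetate 13 (MeLi addition, oxidation, dehydration); vinyl bromide ⇐ enol triflate ⇐ ring B ketone ⇐ hydroboration of the cycloadduct alkene.
- Spiro centre and ring B (formed second) ⇐ Diels–Alder reaction of isoprene with the exocyclic enone 7; ring A (first) is the ring of carvone.
- Dienophile 7 ⇐ (R)-carvone (1,2-methylation, oxidative transposition, Criegee cleavage of the isopropenyl group to OAc, cuprate addition, Saegusa oxidation).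
- Stereochemical relay: C5 of carvone → C3–OAc anchor → spiro C6 → C4–Br → C3–OH.

Assumption: spiro compounds are numbered as spiro[5.5]undecanes, ring A = C1–C5 (C1 carries the ring methyl or its precursor carbonyl, C3 the oxygen, C4 the sp3 bromine, C5 the gem-dimethyl group), C6 = spiro atom, ring B = C7–C11 (C8 = CBr, C9 = C–Me). On this numbering the target is the (3S,4S,6S) isomer, with OH trans to Br and Br on the face of C7.

Step 1
Reactants: 1 (R)-(−)-carvone, (5R)-2-methyl-5-(prop-1-en-2-yl)cyclohex-2-en-1-one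
Product: 2 (5R)-1,2-dimethyl-5-(prop-1-en-2-yl)cyclohex-2-en-1-ol (C1 epimers)
Conditions: MeLi, Et2O, −78 → 0 °C; aq. NH4Cl
Reagents that add atoms: methyllithium, C[Li]
Why: 1,2-addition of the organolithium to the enone carbonyl; the new carbinol centre is uncontrolled and is erased in step 2, while C5 is untouched.

Step 2
Reactants: 2
Product: 3 (5S)-2,3-dimethyl-5-(prop-1-en-2-yl)cyclohex-2-en-1-one
Conditions: [C5H5NH][CrO3Cl] (pyridinium chlorochromate), CH2Cl2, 25 °C
Reagents that add atoms: pyridinium chlorochromate, [O-][Cr](=O)(=O)Cl.c1cc[nH+]cc1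
Why: Babler–Dauben oxidative transposition ([3,3] shift of the tertiary allylic chromate ester, then oxidation) gives the β-methyl enone; the stereocentre is untouched and only its descriptor changes.

Step 3
Reactants: 3
Product: 5 (1S)-3,4-dimethyl-5-oxocyclohex-3-en-1-yl acetate, via methoxy hydroperoxide 4 (not isolated)
Conditions: O3, CH2Cl2/MeOH, −78 °C (stopped at first excess); then Ac2O, Et3N, DMAP, 0 → 25 °C
Reagents that add atoms: ozone, [O-][O+]=O; methanol, CO
Why: ozonolysis selective for the electron-rich isopropenyl group over the conjugated alkene, then Criegee rearrangement in which the ring carbon migrates to oxygen with retention, so the purchased stereocentre becomes the C–OAc centre.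

Step 4
Reactants: 5
Product: 6 (1S)-4,5,5-trimethyl-3-[(trimethylsilyl)oxy]cyclohex-3-en-1-yl acetate
Conditions: Me2CuLi (from CuI + 2 MeLi), Me3SiCl, Et3N, Et2O/THF, −78 → −20 °C
Reagents that add atoms: lithium dimethylcuprate, [Li+].C[Cu-]C; chlorotrimethylsilane, C[Si](C)(C)Cl
Why: silyl-chloride-accelerated cuprate conjugate addition builds the gem-dimethyl carbon (no new stereocentre) and traps the regiodefined enolate as its silyl enol ether; the acetate is inert to the cuprate at low temperature.

Step 5
Reactants: 6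
Product: 7 (1S)-3,3-dimethyl-4-methylidene-5-oxocyclohexyl acetate
Conditions: Pd(OAc)2 (1.05 equiv), MeCN, 25 °C; used at once
Reagents that add atoms: none
Why: Saegusa–Ito oxidation; the divalent palladium enolate has β-hydrogens only on the methyl group (the other neighbour is quaternary), so β-hydride elimination can only give the exocyclic enone.

Step 6
Reactants: 7; 8 isoprene (2-methylbuta-1,3-diene)
Product: 9 (3S,6R)-5,5,9-trimethyl-1-oxospiro[5.5]undec-8-en-3-yl acetate
Conditions: Me2AlCl (0.3 equiv), isoprene (5 equiv), CH2Cl2, −78 → −30 °C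
Reagents that add atoms: none
Why: Lewis-acid-catalysed Diels–Alder reaction with para regiochemistry forms ring B and the spiro centre; the acetoxy group must stay equatorial (axial it would clash 1,3 with a ring methyl), which locks the chair, and isoprene attacks the exocyclic alkene axially, anti to the adjacent axial methyl, so the new C6–C7 bond is cis to OAc.

Step 7
Reactants: 9
Product: 11 (3S,6R)-5,5,9-trimethyl-1,8-dioxospiro[5.5]undecan-3-yl acetate (C9 epimers), via alkylborane 10 (not isolated)
Conditions: BH3·THF, THF, 0 → 25 °C; then [C5H5NH][CrO3Cl] (pyridinium chlorochromate), CH2Cl2, 40 °C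
Reagents that add atoms: pyridinium chlorochromate, [O-][Cr](=O)(=O)Cl.c1cc[nH+]cc1
Why: anti-Markovnikov hydroboration puts boron on C8 and chromate oxidation of the C–B bond gives the ketone directly (any C1 ketone reduced by borane is re-oxidised in the same flask); C9 is set at random and becomes sp2 in step 8.

Step 8
Reactants: 11
Product: 12 (3S,6R)-5,5,9-trimethyl-1-oxo-8-[(trifluoromethanesulfonyl)oxy]spiro[5.5]undec-8-en-3-yl acetate
Conditions: Tf2O (1.05 equiv), 2,6-di-tert-butyl-4-methylpyridine, CH2Cl2, −78 → 0 °C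
Reagents that add atoms: trifluoromethanesulfonic anhydride, O=S(=O)(OS(=O)(=O)C(F)(F)F)C(F)(F)F
Why: enol triflate formation under equilibrating conditions gives the more substituted C8=C9 alkene (C7 is neopentylic), and the C1 ketone, flanked by the quaternary spiro carbon and deactivated by the β-acetoxy group, reacts far more slowly.

Step 9
Reactants: 12
Product: 13 (3S,6R)-8-bromo-5,5,9-trimethyl-1-oxospiro[5.5]undec-8-en-3-yl acetate
Conditions: Ni(OAc)2·4H2O (10 mol %), 1,5-cyclooctadiene (30 mol %), Zn (20 mol %), LiBr (3 equiv), DMA/THF, 25 °C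
Reagents that add atoms: lithium bromide, [Li+].[Br-]
Why: nickel-catalysed halogen exchange of the enol triflate (oxidative addition to zerovalent nickel, triflate–bromide exchange, C–Br reductive elimination) gives the tetrasubstituted vinyl bromide at room temperature without touching ketone or ester.

Step 10
Reactants: 13
Product: 14 (3S,6R)-8-bromo-1,5,5,9-tetramethylspiro[5.5]undec-8-ene-1,3-diol (C1 epimers)
Conditions: MeLi (5 equiv), CeCl3 (2.5 equiv), THF, −78 → 0 °C; aq. NH4Cl
Reagents that add atoms: methyllithium, C[Li]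
Why: organocerium 1,2-addition to the hindered, enolisable C1 ketone avoids β-elimination of the acetate, and excess reagent cleaves the acetate; the vinyl bromide does not exchange with MeLi at this temperature and the new tertiary centre is lost in step 11.

Step 11
Reactants: 14
Product: 16 (6R)-8-bromo-1,5,5,9-tetramethylspiro[5.5]undeca-1,8-dien-3-one, via hydroxy ketone 15 (not isolated)
Conditions: Dess–Martin periodinane, CH2Cl2, 25 °C; then TsOH·H2O (cat.), benzene, 60 °C
Reagents that add atoms: none
Why: oxidation of the secondary alcohol only, then acid-catalysed dehydration of the β-hydroxy ketone through its enol gives the conjugated endocyclic enone.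

Step 12
Reactants: 16
Product: 19 (4S,6S)-4,8-dibromo-1,5,5,9-tetramethylspiro[5.5]undeca-1,8-dien-3-one, via silyl dienol ether 17 (not isolated), via 4R bromo enone 18 (not isolated)
Conditions: LiN(i-Pr)2, Me3SiCl, THF, −78 °C; NBS, −78 → 0 °C; then DBU (0.1 equiv), CH2Cl2, 0 → 25 °C
Reagents that add atoms: N-bromosuccinimide, O=C1CCC(=O)N1Br
Why: kinetic α′-deprotonation and enolate bromination fix the position, and epimerisation through the enolate gives the equatorial bromide; because C7 (whose neighbour C8 is sp2) takes the crowded pseudo-equatorial site beside the C1 methyl and C11 is pseudo-axial, the equatorial bromide lies anti to C11 and on the face of C7, i.e. 4S.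

Step 13
Reactants: 19
Product: 20 (3R,4S,6S)-4,8-dibromo-1,5,5,9-tetramethylspiro[5.5]undeca-1,8-dien-3-ol
Conditions: i-Bu2AlH, CH2Cl2, −78 °C; Rochelle salt work-up
Reagents that add atoms: none
Why: 1,2-reduction of the enone in which hydride adds from the face away from the axial C5 methyl (equatorial attack), giving the axial alcohol cis to the equatorial bromide.

Step 14
Reactants: 20
Product: 22 (3S,4S,6S)-4,8-dibromo-1,5,5,9-tetramethylspiro[5.5]undeca-1,8-dien-3-ol (target), via nitrobenzoate ester 21 (not isolated)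
Conditions: 4-O2NC6H4CO2H, PPh3, DIAD, THF, 0 → 25 °C; then K2CO3 (cat.), MeOH, 25 °C
Reagents that add atoms: 4-nitrobenzoic acid, O=C(O)c1ccc(cc1)[N+](=O)[O-]
Why: Mitsunobu inversion of the axial allylic alcohol (SN2 by the carboxylate; the cis bromine cannot participate) and methanolysis of the ester give the equatorial alcohol trans to bromine, which is the target.

**Compound list**
1 | (R)-(−)-carvone | CC1=CC[C@H](CC1=O)C(C)=C | starting material
2 | (5R)-1,2-dimethyl-5-(prop-1-en-2-yl)cyclohex-2-en-1-ol (C1 epimers) | CC1=CC[C@H](CC1(C)O)C(C)=C | intermediate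
3 | (5S)-2,3-dimethyl-5-(prop-1-en-2-yl)cyclohex-2-en-1-one | CC1=C(C)C[C@H](C(C)=C)CC1=O | intermediate
4 | (5S)-5-(1-hydroperoxy-1-methoxyethyl)-2,3-dimethylcyclohex-2-en-1-one | CC1=C(C)C[C@H](C(C)(OC)OO)CC1=O | intermediate
5 | (1S)-3,4-dimethyl-5-oxocyclohex-3-en-1-yl acetate | CC1=C(C)C[C@H](OC(C)=O)CC1=O | intermediate
6 | (1S)-4,5,5-trimethyl-3-[(trimethylsilyl)oxy]cyclohex-3-en-1-yl acetate | CC1=C(O[Si](C)(C)C)C[C@@H](OC(C)=O)CC1(C)C | intermediate
7 | (1S)-3,3-dimethyl-4-methylidene-5-oxocyclohexyl acetate | C=C1C(=O)C[C@@H](OC(C)=O)CC1(C)C | intermediate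
8 | isoprene | C=CC(C)=C | starting material
9 | (3S,6R)-5,5,9-trimethyl-1-oxospiro[5.5]undec-8-en-3-yl acetate | O=C1C[C@@H](OC(C)=O)CC(C)(C)[C@]12CCC(C)=CC2 | intermediate
10 | C8 alkylborane of 9 (drawn as RBH2) | O=C1C[C@@H](OC(C)=O)CC(C)(C)[C@]12CCC(C)C(B)C2 | intermediate
11 | (3S,6R)-5,5,9-trimethyl-1,8-dioxospiro[5.5]undecan-3-yl acetate (C9 epimers) | O=C1C[C@@H](OC(C)=O)CC(C)(C)[C@]12CCC(C)C(=O)C2 | intermediate
12 | (3S,6R)-5,5,9-trimethyl-1-oxo-8-[(trifluoromethanesulfonyl)oxy]spiro[5.5]undec-8-en-3-yl acetate | O=C1C[C@@H](OC(C)=O)CC(C)(C)[C@]12CCC(C)=C(OS(=O)(=O)C(F)(F)F)C2 | intermediate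
13 | (3S,6R)-8-bromo-5,5,9-trimethyl-1-oxospiro[5.5]undec-8-en-3-yl acetate | O=C1C[C@@H](OC(C)=O)CC(C)(C)[C@]12CCC(C)=C(Br)C2 | intermediate
14 | (3S,6R)-8-bromo-1,5,5,9-tetramethylspiro[5.5]undec-8-ene-1,3-diol (C1 epimers) | CC1(O)C[C@@H](O)CC(C)(C)[C@]12CCC(C)=C(Br)C2 | intermediate
15 | (6R)-8-bromo-1-hydroxy-1,5,5,9-tetramethylspiro[5.5]undec-8-en-3-one | CC1(O)CC(=O)CC(C)(C)[C@]12CCC(C)=C(Br)C2 | intermediate
16 | (6R)-8-bromo-1,5,5,9-tetramethylspiro[5.5]undeca-1,8-dien-3-one | CC1=CC(=O)CC(C)(C)[C@]12CCC(C)=C(Br)C2 | intermediate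
17 | {[(6S)-8-bromo-1,5,5,9-tetramethylspiro[5.5]undeca-1,3,8-trien-3-yl]oxy}trimethylsilane | CC1=CC(O[Si](C)(C)C)=CC(C)(C)[C@]12CCC(C)=C(Br)C2 | intermediate
18 | (4R,6S)-4,8-dibromo-1,5,5,9-tetramethylspiro[5.5]undeca-1,8-dien-3-one | CC1=CC(=O)[C@H](Br)C(C)(C)[C@]12CCC(C)=C(Br)C2 | intermediate
19 | (4S,6S)-4,8-dibromo-1,5,5,9-tetramethylspiro[5.5]undeca-1,8-dien-3-one | CC1=CC(=O)[C@@H](Br)C(C)(C)[C@]12CCC(C)=C(Br)C2 | intermediate
20 | (3R,4S,6S)-4,8-dibromo-1,5,5,9-tetramethylspiro[5.5]undeca-1,8-dien-3-ol | CC1=C[C@@H](O)[C@@H](Br)C(C)(C)[C@]12CCC(C)=C(Br)C2 | intermediate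
21 | (3S,4S,6S)-4,8-dibromo-1,5,5,9-tetramethylspiro[5.5]undeca-1,8-dien-3-yl 4-nitrobenzoate | CC1=C[C@H](OC(=O)c3ccc(cc3)[N+](=O)[O-])[C@@H](Br)C(C)(C)[C@]12CCC(C)=C(Br)C2 | intermediate
22 | (3S,4S,6S)-4,8-dibromo-1,5,5,9-tetramethylspiro[5.5]undeca-1,8-dien-3-ol | CC1=C[C@H](O)[C@@H](Br)C(C)(C)[C@]12CCC(C)=C(Br)C2 | target

**Totals**
Total step count: 14. Longest linear sequence: 14 (fully linear; isoprene enters at step 6).

**Steps most likely to fail**

Step 6 (facial selectivity of the cycloaddition; the dienophile dimerises and can lose AcOH under Lewis acid). The fallback sets out from 7 and comes back at 9, building ring B by metathesis instead of cycloaddition. Copper-mediated conjugate addition of 2-methylallylmagnesium chloride (CuBr·SMe2, Me3SiCl, THF, −78 °C) to the exocyclic enone, followed by C-allylation of the resulting enolate with allyl bromide on the same axial face, gives (1S,4R)-3,3-dimethyl-4-(3-methylbut-3-en-1-yl)-5-oxo-4-(prop-2-en-1-yl)cyclohexyl acetate F1. Ring-closing metathesis with the second-generation Grubbs catalyst (CH2Cl2, 40 °C) then closes the trisubstituted cyclohexene and gives 9.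

Step 8 (chemoselectivity between the two ketones and regiochemistry of the enol triflate). The fallback sets out from 11 and comes back at 13, bypassing 12. Hydrazine hydrate (1.1 equiv, EtOH, 0 °C) condenses with the less hindered ring B ketone to give (3S,6R)-8-hydrazinylidene-5,5,9-trimethyl-1-oxospiro[5.5]undecan-3-yl acetate F2. NBS in pyridine (Barton-type vinyl halide synthesis) converts it into the vinyl bromide 13 with loss of N2; the cationic intermediate should lose its proton from the tertiary C9 rather than the neopentylic C7.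

Step 12 (the C4 epimer ratio rests on a small conformational preference of ring B that I have argued from models, not from precedent; base may also cause side reactions of the bromo enone). The fallback sets out from 16 and comes back at the target 22, making steps 13 and 14 unnecessary. Luche reduction (NaBH4, CeCl3·7H2O, MeOH, −78 °C) gives (6R)-8-bromo-1,5,5,9-tetramethylspiro[5.5]undeca-1,8-dien-3-ol F3 (either C3 epimer), and dehydration with Martin sulfurane gives (6S)-8-bromo-1,5,5,9-tetramethylspiro[5.5]undeca-1,3,8-triene F4. NBS in THF/H2O at 0 °C then adds Br+ to the diene terminus C4 and water to the allylic C3 in an anti sense, which builds the trans bromohydrin directly. Here the C4 configuration is decided kinetically in a bromonium opening, not by equilibration, so the facial outcome is decided by a different criterion than in step 12.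

Further compounds
F1 | step 6 | (1S,4R)-3,3-dimethyl-4-(3-methylbut-3-en-1-yl)-5-oxo-4-(prop-2-en-1-yl)cyclohexyl acetate | O=C1C[C@@H](OC(C)=O)CC(C)(C)[C@]1(CC=C)CCC(C)=C
F2 | step 8 | (3S,6R)-8-hydrazinylidene-5,5,9-trimethyl-1-oxospiro[5.5]undecan-3-yl acetate (C9 epimers) | O=C1C[C@@H](OC(C)=O)CC(C)(C)[C@]12CCC(C)C(=NN)C2
F3 | step 12 | (6R)-8-bromo-1,5,5,9-tetramethylspiro[5.5]undeca-1,8-dien-3-ol (C3 epimers) | CC1=CC(O)CC(C)(C)[C@]12CCC(C)=C(Br)C2
F4 | step 12 | (6S)-8-bromo-1,5,5,9-tetramethylspiro[5.5]undeca-1,3,8-triene | CC1=CC=CC(C)(C)[C@]12CCC(C)=C(Br)C2
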